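A curve still rising at its last reading is easily carried further, and the pitfall is that epsilon and beta rise under less second nucleophile than this flask holds.

| setting | epsilon | beta | flask |
|---|---|---|---|
| substrate | 0.014 M | 0.014 M | 0.014 M |
| first nucleophile | 1.2 equiv | 1.2 equiv | 1.20 equiv |
| second nucleophile | 0.50 equiv | 0.75 equiv | 1.00 equiv |
| remark | run made earlier | run made earlier |  |
| time |  |  | 4.0 h |

- epsilon (time / h: target / %): 0.667: 9.5; 0.833: 10.0; 1.00: 11.7; 1.33: 13.0; 2.00: 14.6; 2.50: 18.4; 3.00: 19.0
- beta (time / h: target / %): 0.667: 7.3; 0.833: 10.8; 1.00: 9.3; 1.33: 12.1; 2.00: 12.5; 2.50: 15.8; 3.00: 15.1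

(standard deviation of a reading: 1 percentage point)

- the analysis behind the earlier runs scatters by 1 percentage point, standard deviation

* when, up to 4.0 h, the flask holds most target
* the amount of target, in percent of the substrate charged, at that time
* the first time at which target reaches 3.5%, in the same percent

I first asked how fast second nucleophile might consume target. Over the readings from 2.00 h to 3.00 h, beta sums lower than epsilon. Target there is about 1.25 h old on average if it grew evenly, so I took the log gap between the sums as loss over that age. This gives the flask's pseudo-first-order lifetime of target against second nucleophile: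

gap = 0.181

τ = 1.73 h

But the sums differ by 8.6 percentage points, and that difference scatters by 2.4 points, so τ is rough. The readings from 0.667 h to 1.00 h also show a gap of 0.130, where τ predicts 0.0603. Part of the gap may therefore arise before target forms, and τ may be longer.

Still, 4.0 h is 2.31 lifetimes. Target stops rising where it equals making rate times τ. Late in epsilon, whose lifetime is twice τ, the net rise plus the loss gives:

making rate × τ = 14.9%

The first epsilon reading gives 24.6%, so in epsilon making appeared to slow. I expected a peak before 4.0 h, not above 14.9%. At epsilon's early pace, 3.5% takes 0.246 h.

The forecast gave 4 h (3.2 h to 4 h), 16% (13% to 19%) and 0.15 h (0.06 h to 0.35 h), reasoning that “Neither run shows a maximum, so I expect the best point to be at the 4.0 h limit”.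

The flask gives 11.7% at 2.44 h, and reaches 3.5% at 0.275 h.

    substrate → intermediate (k = 0.369 h⁻¹)
    first nucleophile + intermediate → target (k = 33500 M⁻¹ h⁻¹)
    second nucleophile + intermediate → other capture product (k = 16700 M⁻¹ h⁻¹)
    intermediate → solvolysis product (k = 624 h⁻¹)
    second nucleophile + target → over-reaction product (k = 41.3 M⁻¹ h⁻¹)

At 1.32 h the flask still made target 1.60 times faster than it used it up, and the two rates met at 2.44 h, which is 1.41 of my lifetimes; 4.0 h lay past that peak, and the flask then held 10.5% of target. Read at 1.0 h, the same flask should hold over-reaction product at 0.289 of its target, taking the average age as half the time; it holds 2.91% against 8.99%, a ratio of 0.324.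

The runs are simulated for an exercise; scatter was added.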